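We compare two rates in Tuesday's flask: how fast the unconverted share (whatever of the charged Q is not yet E) drains, and how fast that drain itself fades.

the same everywhere: Q 0.50 M

|  | Z | G | remark | time |
|---|---|---|---|---|
| Tuesday's | 2 equiv | 15 mol% | the very flask that is asked about, followed so far |  |
| Thursday's | 2 equiv | 10 mol% | run made earlier |  |
| flask | 2.00 equiv | 15 mol% |  | 8.0 d |

Tuesday's run (percent of the Q charged)

| time / d | E / % | Q / % |
|---|---|---|
| 1.25 | 45.6 | 10.4 |
| 2.50 | 61.7 | 8.5 |
| 4.00 | 71.8 | 8.6 |
| 5.00 | 73.8 | 6.9 |

Thursday's run (percent of the Q charged)

| time / h | E / % | Q / % |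
|---|---|---|
| 6.00 | 15.8 | 29.1 |
| 12.0 | 22.1 | 18.4 |
| 20.0 | 30.8 | 16.8 |
| 25.0 | 33.5 | 15.3 |

(standard deviation of a reading: 1 percentage point)

- E that was removed still counts
- the numbers in the tables scatter by 1 percentage point (one standard deviation)
- additions bring no volume worth counting

- spring: at 8.0 d add Z, 50.0% of the amount charged, then wait 15 d
- dawn: change nothing and wait 15 d more
- summer: at 8.0 d add G, 100% of the amount charged, then wait 15 d
- dusk: at 8.0 d take out 90% of the E then present, then wait 15 d

1. E, in percent of the Q first charged, at 8.0 d
2. what to do for the largest gain in E; "none" if nothing gains more than 2 percentage points (spring / dawn / summer / dusk / none)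
3. E present, with what was taken out counted in, in percent of the Q first charged, after dawn
4. E present, with what was taken out counted in, in percent of the Q first charged, after summer

From 1.25 d to 2.50 d the pseudo-first-order drain constant of that share is 0.281 d⁻¹. From 2.50 d to 5.00 d it is 0.152 d⁻¹. So it fades by 0.328 d⁻¹, a reading with a half-life of 2.12 d. Back at the start the drain reads 0.519 d⁻¹.

But these are scattered readings, so we try a different run. Thursday's flask drains at 0.298 d⁻¹, which scaled to Tuesday's loading is 0.447 d⁻¹. Tuesday's line gives 0.420 d⁻¹ at that moment. These two readings lie near each other, as a drain in step with the loading of G would have them. Whether cG itself is fading, these readings cannot prove, but we commit to it.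

We carry the reach: the drain constant divided by the fade constant, which counts the e-foldings of the unconverted share that the G still working can perform. At the start it is 1.58. It crosses unity at 1.40 d, and after that, on these readings, the drain constant stands below the fade constant.

Spending the reach from the reading at 5.00 d, we expect E of 78.4% at 8.0 d. Waiting then brings 80.7%. Fresh G restores a full reach and brings 96.0%, so we would choose summer, a gain larger than waiting gives.

Could Z be what fades? At one Z per E, 63.1% of the Z charged stands at 5.00 d, and with Z charged at 2 equiv, Q is the limiting reagent.

The forecast differs from us: 84% now, 97.5% after dawn, 99.5% after summer, and best none. Its ground: “That points to product inhibition”.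

The flask gives 79.4%, 82.7% after dawn and 96.2% after summer. Best is summer, gaining 17 percentage points against 3.3 points for dawn.

    Q + G → G + X (k = 1.10 L mol⁻¹ h⁻¹)
    Z + G + X → G + E (k = 34.6 L² mol⁻² h⁻¹)
    Q ⇌ J (K = 3.03, k = 0.226 h⁻¹)
    G → D (k = 0.0118 h⁻¹)

At 8.00 d Tuesday's flask holds 10.4% of its G and 89.6% as D. The reach left then is 0.115. Spent on the simulated 79.4%, it gives 81.6%, against 82.7% after dawn. The neighbouring flask is the same charge read at 5.0 d. The reach left there is 0.306, which is 19.4% of the reach at the start. That neighbour holds 24.3% of its G, and its E stands at 74.0%.

The earlier runs and the new flask come from a simulation on assumed constants.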